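Start from the ratio.

| setting | autumn | midnight | flask |
|---|---|---|---|
| substrate | 28 mM | 44 mM | 20 mM |
| first nucleophile | 60 mM | 60 mM | 60.0 mM |
| gas | 2 mM (held) | 2 mM (held) | 2.0 mM (held) |
| remark | run made earlier | run made earlier |  |
| time |  |  | 12 h |

| run | time / h | other capture product / % | target / % |
|---|---|---|---|
| autumn | 0.667 | 45.6 | 19.5 |
| autumn | 2.00 | 58.5 | 26.5 |
| autumn | 3.00 | 60.2 | 25.7 |
| autumn | 5.00 | 59.9 | 25.6 |
| autumn | 8.00 | 59.7 | 23.7 |
| autumn | 10.0 | 59.8 | 25.7 |
| midnight | 1.50 | 53.5 | 23.8 |
| midnight | 3.00 | 56.1 | 26.8 |
| midnight | 5.00 | 57.8 | 27.5 |
| midnight | 6.00 | 54.7 | 25.4 |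
| midnight | 8.00 | 55.9 | 26.4 |
| midnight | 10.0 | 56.5 | 23.5 |

(each reading ± 1 percentage point)

1. share of other capture product in other capture product plus target at 50 s
2. share of other capture product in other capture product plus target at 25 min
3. share of other capture product in other capture product plus target at 12 h
4. which of other capture product and target there is more of at 12 h

- at the start none of the gas is in solution
- a reading or a percentage of target counts all its forms, free or not

From 3.00 h on, the readings of both runs stay level within their scatter. Target reads on average 25.2 % in the autumn run and 25.9 % in the midnight run. Other capture product per target reads 2.38 and 2.17. Target competes through first nucleophile, so that ratio is multiplied by the mean of the first nucleophile charged and the first nucleophile left. The product is the capture constant, a selectivity factor in mM.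

| Flask | Substrate | Mean first nucleophile | Capture constant | Ratio |
|---|---|---|---|---|
| autumn | 28 mM | 56.5 mM | 134 mM | 2.38 |
| midnight | 44 mM | 54.3 mM | 118 mM | 2.17 |
| flask | 20 mM | 57.5 mM | 143 mM | 2.48 |

Read downward, the constant falls with the charge of substrate, so the flask's entry is taken on the line through the two runs. Its mean first nucleophile borrows the autumn target level. The ratio 2.48 exceeds one, so other capture product leads, with a share of 71.3 % at 12 h. The autumn share already reads 70.0 % at 0.667 h, so 25 min should lie near that level. But 50 s is far earlier than the first reading of either run, and no gas is in solution at the start, so that share should lie below the plateau.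

The forecast gives 86 %, 72.5 % and 71 % with other capture product ahead, and it differs from this reckoning at 50 s: “so the share is clearly higher”.

The flask gives 39.3 %, 69.6 % and 72.2 %, with other capture product ahead.

    crystals ⇌ target, rate k1*(cs1 - [target]) while solid is left; crystals form when [target] > cs1 (solubility = 13.0 mM, k = 1.60 min⁻¹)
    intermediate → solvolysis product (k = 26.0 min⁻¹)
    gas ⇌ second nucleophile, rate k3*(csat - [second nucleophile]) (kL = 0.670 min⁻¹)
    first nucleophile + intermediate → target (k = 700 L mol⁻¹ min⁻¹)
    second nucleophile ⇌ dormant form (K = 160, k = 0.0230 min⁻¹)
    second nucleophile + intermediate → other capture product (k = 72000 L mol⁻¹ min⁻¹)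
    substrate → intermediate (k = 0.0400 min⁻¹)

Other capture product draws level with target at 0.0278 h. At 12 h it stands at 61.3 % against 23.5 % of target, so the flask's capture constant is 150 mM, above the 143 mM reckoned. With 150 mM of first nucleophile and 42.5 % target, 143 mM gives a ratio of 0.979, a share of 49.5 %; that neighbour flask stands at 52.4 %.

All runs are calculated from invented constants; noise was put on by code.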